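The quinone ring (C1, C2, C3, C4, C4a, C8a) is opened at its C2–C3 bond. C2 and C3 each lie α to one of the carbonyls C1 and C4, and both carbonyls hang on the benzo ring, so the cut leaves an acyclic 1,2-diacylbenzene: an ethyl ketone beside the ketone that carries the whole C40 chain. In the key step its dienolate is oxidised with CuCl2; the two α-carbons couple, the ring closes, and the resulting diketone, the keto tautomer of the quinol, is oxidised on to the quinone in the same flask. The chain is built from geranylgeraniol and farnesyl acetate, its stereocentre by asymmetric hydrogenation.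

Key step: step 16

Remark: 1 and 4 are taken as the single all-E isomers, and the stereocentre of the target (C7 of the side chain) is (R); it derives from C3 of alcohol 11, whose descriptor is (S) only because the substituent priorities differ.

Step 1
Reactants: 1 geranylgeraniol
Product: 2 geranylgeranyl bromide
Conditions: PBr3 (0.4 equiv), Et2O, 0 °C
Reagents that add atoms: phosphorus tribromide, BrP(Br)Br
Why: Conversion of a primary allylic alcohol into the bromide by PBr3 at low temperature, which should proceed without allylic transposition or loss of the E geometry.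

Step 2
Reactants: 2 geranylgeranyl bromide
Product: 3 geranylgeranyl p-tolyl sulfone
Conditions: sodium p-toluenesulfinate (TolSO2Na), DMF, rt
Reagents that add atoms: sodium p-toluenesulfinate, Cc1ccc(cc1)S(=O)[O-].[Na+]
Why: SN2 S-alkylation of the sulfinate by the primary allylic bromide should give the allylic sulfone with the olefin geometry unchanged.

Step 3
Reactants: 4 (2E,6E)-farnesyl acetate
Product: 5 12-hydroxyfarnesyl acetate
Conditions: SeO2 (0.1 equiv), t-BuOOH (3 equiv), salicylic acid (0.1 equiv), CH2Cl2, rt; then NaBH4 (0.3 equiv), MeOH, 0 °C to return over-oxidised enal to the alcohol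
Reagents that add atoms: tert-butyl hydroperoxide, CC(C)(C)OO; selenium dioxide (catalytic oxygen carrier), O=[Se]=O
Why: Selenium dioxide allylic oxidation (ene reaction then [2,3]-sigmatropic shift) should attack the most electron-rich, terminal olefin at its E-methyl group and give the (E)-allylic alcohol, the olefin next to the acetate being deactivated.

Step 4
Reactants: 5 12-hydroxyfarnesyl acetate
Product: 6 12-bromofarnesyl acetate
Conditions: CBr4, PPh3, CH2Cl2, 0 °C
Reagents that add atoms: carbon tetrabromide, BrC(Br)(Br)Br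
Why: Appel bromination of the primary allylic alcohol under neutral conditions should leave the acetate and the three E olefins untouched.

Step 5
Reactants: 3 geranylgeranyl p-tolyl sulfone and 6 12-bromofarnesyl acetate
Product: 8 C35 sulfonyl acetate, via lithiated sulfone 7 (not isolated)
Conditions: n-BuLi (1.0 equiv), THF/DMPU, −78 °C; then 6, −78 °C
Reagents that add atoms: none
Why: Biellmann coupling, in which the sulfone-stabilised allyl anion is alkylated at its α-carbon by the primary allylic bromide (SN2) at −78 °C faster than it attacks the acetate; the sulfonyl-bearing centre C13 forms racemic and is erased in step 6.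

Step 6
Reactants: 8 C35 sulfonyl acetate
Product: 10 all-E-heptaprenol, via sulfonyl alkoxide 9 (not isolated)
Conditions: LiBHEt3 (5 equiv), THF, 0 °C; then PdCl2(dppp) (5 mol %), 0 °C to rt
Reagents that add atoms: none
Why: LiBHEt3 first reduces the acetate to alkoxide 9, which zerovalent palladium cannot ionise, and the palladium-catalysed reductive desulfonylation then delivers hydride to the less substituted terminus of the π-allyl complex (the former sulfonyl carbon), so the trisubstituted olefin should keep its position and E geometry.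

Step 7
Reactants: 10 all-E-heptaprenol
Product: 11 (3S)-2,3-dihydroheptaprenol
Conditions: H2 (100 atm), Ru(OAc)2[(R)-BINAP] (0.5 mol %), MeOH/CH2Cl2, 25 °C
Reagents that add atoms: none
Why: Noyori asymmetric hydrogenation, in which the ruthenium–BINAP dicarboxylate reduces only the olefin that chelates through the allylic hydroxyl (the six remote olefins stay) and the (R)-BINAP ligand directs hydrogen to the face of the (E)-allylic alcohol that gives the (3S) alcohol, as in the conversion of geraniol into (S)-citronellol.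

Step 8
Reactants: 11 (3S)-2,3-dihydroheptaprenol
Product: 12 (3S)-iodide
Conditions: I2, PPh3, imidazole, CH2Cl2, 0 °C to rt
Reagents that add atoms: iodine, II
Why: Appel-type iodination of the primary alcohol through its alkoxyphosphonium salt; the stereocentre two carbons away is not involved.

Step 9
Reactants: 12 (3S)-iodide
Product: 14 terminal alkyne, via silylalkyne 13 (not isolated)
Conditions: 1-(trimethylsilyl)propyne, n-BuLi, THF, −20 °C; 12, −78 °C to rt; then K2CO3, MeOH, rt
Reagents that add atoms: 1-(trimethylsilyl)propyne, CC#C[Si](C)(C)C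
Why: SN2 alkylation of the propargylic carbon of lithiated 1-(trimethylsilyl)propyne by the primary iodide, the silyl group blocking the acetylenic terminus and then being removed by base-catalysed methanolysis.

Step 10
Reactants: 14 terminal alkyne
Product: 17 C40 allylic alcohol, via alkenylalane 15 (not isolated), via lithium alanate 16 (not isolated)
Conditions: Me3Al (2.5 equiv), Cp2ZrCl2 (0.25 equiv), CH2Cl2, 0 °C to rt; volatiles removed; n-BuLi, hexane/THF, −78 °C; (CH2O)n, −78 °C to rt
Reagents that add atoms: trimethylaluminium, C[Al](C)C; formaldehyde (charged as paraformaldehyde), C=O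
Why: Negishi zirconium-catalysed carboalumination adds methyl and aluminium syn across the terminal alkyne with methyl on the internal carbon, which fixes the (2E) geometry, and the alanate formed with n-BuLi is hydroxymethylated by formaldehyde with retention; the isolated trisubstituted olefins do not react.

Step 11
Reactants: 17 C40 allylic alcohol
Product: 18 C40 allylic bromide
Conditions: PBr3 (0.4 equiv), Et2O, 0 °C
Reagents that add atoms: phosphorus tribromide, BrP(Br)Br
Why: Same mild bromination as in step 1, which should give the primary allylic bromide without transposition or E/Z isomerisation.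

Step 12
Reactants: 19 2'-bromopropiophenone
Product: 20 bromoaryl dioxolane
Conditions: ethylene glycol, TsOH (cat.), toluene, reflux, Dean–Stark trap
Reagents that add atoms: ethylene glycol, OCCO
Why: Acid-catalysed ketalisation with azeotropic removal of water masks the ethyl ketone for the organolithium and enolate steps that follow.

Step 13
Reactants: 20 bromoaryl dioxolane
Product: 22 ketal methyl ketone, via aryllithium 21 (not isolated)
Conditions: n-BuLi, THF, −78 °C; then N-methoxy-N-methylacetamide, −78 to 0 °C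
Reagents that add atoms: N-methoxy-N-methylacetamide, CC(=O)N(C)OC
Why: Bromine–lithium exchange followed by Weinreb acylation, whose chelated tetrahedral adduct prevents a second addition.

Step 14
Reactants: 22 ketal methyl ketone (2.5 equiv) and 18 C40 allylic bromide
Product: 24 ketal ketone, via lithium enolate 23 (not isolated)
Conditions: LDA (LiN(iPr)2), THF, −78 °C; then 18, DMPU, −78 to −20 °C
Reagents that add atoms: none
Why: SN2 alkylation of the lithium enolate (the ketone has a single enolisable site) by the primary allylic bromide, with the enolate in excess to suppress dialkylation.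

Step 15
Reactants: 24 ketal ketone
Product: 25 diketone
Conditions: 1 M aq. HCl, THF, rt
Reagents that add atoms: water, O
Why: Acid-catalysed hydrolysis of the dioxolane under conditions too mild to protonate the trisubstituted olefins.

Step 16
Reactants: 25 diketone
Product: 29 target quinone, via dilithium dienolate 26 (not isolated), via dihydroquinone diketone 27 (not isolated), via quinol 28 (not isolated)
Conditions: LDA (LiN(iPr)2, 2.4 equiv), THF, −78 °C, 25 added slowly to the base; CuCl2 (4.5 equiv) in DMF, −78 °C to rt; aq. NH4Cl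
Reagents that add atoms: none
Why: LDA removes the only enolisable protons, those at the future C2 and C3, and divalent copper oxidises one enolate of dienolate 26 to an α-keto radical that is captured by the neighbouring enolate carbon, a second electron transfer completing the C2–C3 bond of diketone 27. The closest known reaction type is the intramolecular oxidative coupling of ketone dienolates with CuCl2 to cyclic 1,4-diketones. The six-membered ring closes in the 6-endo-trig mode, since the accepting enolate C1=C2 lies inside the new ring. The stereocentres formed at C2 and C3 of 27 are uncontrolled and both vanish when amine-promoted enolisation gives quinol 28, which the excess CuCl2 oxidises to the quinone, so the remote (R)-centre of the chain remains the only stereocentre. The step needs C–C coupling within the molecule in preference to aldol addition and to attack on the olefins: the only aldol open to the mono-enolate is a disfavoured 5-(enolendo)-exo-trig closure, slow addition of 25 to excess base ensures double deprotonation, and the nearest olefin could be reached only by 3-exo or 4-endo cyclisation.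

Compound list

1 | (2E,6E,10E)-geranylgeraniol, (2E,6E,10E)-3,7,11,15-tetramethylhexadeca-2,6,10,14-tetraen-1-ol | CC(C)=CCC/C(C)=C/CC/C(C)=C/CC/C(C)=C/CO | starting material
2 | (2E,6E,10E)-1-bromo-3,7,11,15-tetramethylhexadeca-2,6,10,14-tetraene | CC(C)=CCC/C(C)=C/CC/C(C)=C/CC/C(C)=C/CBr | intermediate
3 | (2E,6E,10E)-geranylgeranyl p-tolyl sulfone | CC(C)=CCC/C(C)=C/CC/C(C)=C/CC/C(C)=C/CS(=O)(=O)c1ccc(C)cc1 | intermediate
4 | (2E,6E)-farnesyl acetate | CC(C)=CCC/C(C)=C/CC/C(C)=C/COC(C)=O | starting material
5 | (2E,6E,10E)-12-hydroxy-3,7,11-trimethyldodeca-2,6,10-trien-1-yl acetate | OC/C(C)=C/CC/C(C)=C/CC/C(C)=C/COC(C)=O | intermediate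
6 | (2E,6E,10E)-12-bromo-3,7,11-trimethyldodeca-2,6,10-trien-1-yl acetate | BrC/C(C)=C/CC/C(C)=C/CC/C(C)=C/COC(C)=O | intermediate
7 | 1-lithio derivative of sulfone 3 (α-sulfonyl allyllithium) | CC(C)=CCC/C(C)=C/CC/C(C)=C/CC/C(C)=C/C([Li])S(=O)(=O)c1ccc(C)cc1 | intermediate
8 | (2E,6E,10E,14E,18E,22E)-3,7,11,15,19,23,27-heptamethyl-13-(4-methylbenzenesulfonyl)octacosa-2,6,10,14,18,22,26-heptaen-1-yl acetate, racemic at C13 | CC(C)=CCC/C(C)=C/CC/C(C)=C/CC/C(C)=C/C(S(=O)(=O)c1ccc(C)cc1)C/C(C)=C/CC/C(C)=C/CC/C(C)=C/COC(C)=O | intermediate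
9 | lithium alkoxide of the 13-sulfonyl heptaprenol (8 without its acetyl group) | CC(C)=CCC/C(C)=C/CC/C(C)=C/CC/C(C)=C/C(S(=O)(=O)c1ccc(C)cc1)C/C(C)=C/CC/C(C)=C/CC/C(C)=C/CO[Li] | intermediate
10 | all-E-heptaprenol, (2E,6E,10E,14E,18E,22E)-3,7,11,15,19,23,27-heptamethyloctacosa-2,6,10,14,18,22,26-heptaen-1-ol | CC(C)=CCC/C(C)=C/CC/C(C)=C/CC/C(C)=C/CC/C(C)=C/CC/C(C)=C/CC/C(C)=C/CO | intermediate
11 | (3S,6E,10E,14E,18E,22E)-3,7,11,15,19,23,27-heptamethyloctacosa-6,10,14,18,22,26-hexaen-1-ol | CC(C)=CCC/C(C)=C/CC/C(C)=C/CC/C(C)=C/CC/C(C)=C/CC/C(C)=C/CC[C@H](C)CCO | intermediate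
12 | (3S,6E,10E,14E,18E,22E)-1-iodo-3,7,11,15,19,23,27-heptamethyloctacosa-6,10,14,18,22,26-hexaene | CC(C)=CCC/C(C)=C/CC/C(C)=C/CC/C(C)=C/CC/C(C)=C/CC/C(C)=C/CC[C@H](C)CCI | intermediate
13 | trimethyl[(6R,9E,13E,17E,21E,25E)-6,10,14,18,22,26,30-heptamethylhentriaconta-9,13,17,21,25,29-hexaen-1-yn-1-yl]silane | CC(C)=CCC/C(C)=C/CC/C(C)=C/CC/C(C)=C/CC/C(C)=C/CC/C(C)=C/CC[C@H](C)CCCC#C[Si](C)(C)C | intermediate
14 | (6R,9E,13E,17E,21E,25E)-6,10,14,18,22,26,30-heptamethylhentriaconta-9,13,17,21,25,29-hexaen-1-yne | CC(C)=CCC/C(C)=C/CC/C(C)=C/CC/C(C)=C/CC/C(C)=C/CC/C(C)=C/CC[C@H](C)CCCC#C | intermediate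
15 | dimethyl[(1E,6R,9E,13E,17E,21E,25E)-2,6,10,14,18,22,26,30-octamethylhentriaconta-1,9,13,17,21,25,29-heptaen-1-yl]alane | CC(C)=CCC/C(C)=C/CC/C(C)=C/CC/C(C)=C/CC/C(C)=C/CC/C(C)=C/CC[C@H](C)CCC/C(C)=C/[Al](C)C | intermediate
16 | lithium butyl(dimethyl)alanate of 15 (butyl added to aluminium) | CC(C)=CCC/C(C)=C/CC/C(C)=C/CC/C(C)=C/CC/C(C)=C/CC/C(C)=C/CC[C@H](C)CCC/C(C)=C/[Al-](C)(C)CCCC.[Li+] | intermediate
17 | (2E,7R,10E,14E,18E,22E,26E)-3,7,11,15,19,23,27,31-octamethyldotriaconta-2,10,14,18,22,26,30-heptaen-1-ol | CC(C)=CCC/C(C)=C/CC/C(C)=C/CC/C(C)=C/CC/C(C)=C/CC/C(C)=C/CC[C@H](C)CCC/C(C)=C/CO | intermediate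
18 | (2E,7R,10E,14E,18E,22E,26E)-1-bromo-3,7,11,15,19,23,27,31-octamethyldotriaconta-2,10,14,18,22,26,30-heptaene | CC(C)=CCC/C(C)=C/CC/C(C)=C/CC/C(C)=C/CC/C(C)=C/CC/C(C)=C/CC[C@H](C)CCC/C(C)=C/CBr | intermediate
19 | 1-(2-bromophenyl)propan-1-one (2'-bromopropiophenone) | CCC(=O)c1ccccc1Br | starting material
20 | 2-(2-bromophenyl)-2-ethyl-1,3-dioxolane | CCC1(OCCO1)c1ccccc1Br | intermediate
21 | [2-(2-ethyl-1,3-dioxolan-2-yl)phenyl]lithium | CCC1(OCCO1)c1ccccc1[Li] | intermediate
22 | 1-[2-(2-ethyl-1,3-dioxolan-2-yl)phenyl]ethan-1-one | CCC1(OCCO1)c1ccccc1C(C)=O | intermediate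
23 | lithium enolate of 22 | CCC1(OCCO1)c1ccccc1C(=C)O[Li] | intermediate
24 | (4E,9R,12E,16E,20E,24E,28E)-1-[2-(2-ethyl-1,3-dioxolan-2-yl)phenyl]-5,9,13,17,21,25,29,33-octamethyltetratriaconta-4,12,16,20,24,28,32-heptaen-1-one | CC(C)=CCC/C(C)=C/CC/C(C)=C/CC/C(C)=C/CC/C(C)=C/CC/C(C)=C/CC[C@H](C)CCC/C(C)=C/CCC(=O)c1ccccc1C1(CC)OCCO1 | intermediate
25 | (4E,9R,12E,16E,20E,24E,28E)-5,9,13,17,21,25,29,33-octamethyl-1-(2-propanoylphenyl)tetratriaconta-4,12,16,20,24,28,32-heptaen-1-one | CC(C)=CCC/C(C)=C/CC/C(C)=C/CC/C(C)=C/CC/C(C)=C/CC/C(C)=C/CC[C@H](C)CCC/C(C)=C/CCC(=O)c1ccccc1C(=O)CC | intermediate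
26 | dilithium (Z,Z)-dienolate of 25 (both ketones enolised, O–Li cis to the alkyl group on each enolate carbon) | CC(C)=CCC/C(C)=C/CC/C(C)=C/CC/C(C)=C/CC/C(C)=C/CC/C(C)=C/CC[C@H](C)CCC/C(C)=C/C/C=C(\O[Li])c1ccccc1C(/O[Li])=C/C | intermediate
27 | 2-methyl-3-[(2E,7R,10E,14E,18E,22E,26E)-3,7,11,15,19,23,27,31-octamethyldotriaconta-2,10,14,18,22,26,30-heptaen-1-yl]-2,3-dihydronaphthalene-1,4-dione, mixture of C2/C3 diastereomers | CC(C)=CCC/C(C)=C/CC/C(C)=C/CC/C(C)=C/CC/C(C)=C/CC/C(C)=C/CC[C@H](C)CCC/C(C)=C/CC1C(C)C(=O)c2ccccc2C1=O | intermediate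
28 | 2-methyl-3-[(2E,7R,10E,14E,18E,22E,26E)-3,7,11,15,19,23,27,31-octamethyldotriaconta-2,10,14,18,22,26,30-heptaen-1-yl]naphthalene-1,4-diol | CC(C)=CCC/C(C)=C/CC/C(C)=C/CC/C(C)=C/CC/C(C)=C/CC/C(C)=C/CC[C@H](C)CCC/C(C)=C/Cc1c(C)c(O)c2ccccc2c1O | intermediate
29 | 2-methyl-3-[(2E,7R,10E,14E,18E,22E,26E)-3,7,11,15,19,23,27,31-octamethyldotriaconta-2,10,14,18,22,26,30-heptaen-1-yl]naphthalene-1,4-dione | CC(C)=CCC/C(C)=C/CC/C(C)=C/CC/C(C)=C/CC/C(C)=C/CC/C(C)=C/CC[C@H](C)CCC/C(C)=C/CC1=C(C)C(=O)c2ccccc2C1=O | target

Total step count: 16.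
Longest linear sequence: 12 steps (4 → 5 → 6 → 8 → 10 → 11 → 12 → 14 → 17 → 18 → 24 → 25 → 29, that is steps 3 to 11 and 14 to 16).

Steps most likely to fail

Step 16. The oxidation may couple enolates of different molecules or chlorinate an enolate carbon instead of closing the ring, or the dihydro diketone may not be carried through to the quinone. The fallback sets out from bromide 18 and returns at target 29, closing the same bond by an anionic carbocyclisation. Sonogashira coupling of 2'-bromoacetophenone with propyne (Pd(PPh3)2Cl2, copper monoiodide CuI, Et3N) would give 1-[2-(prop-1-yn-1-yl)phenyl]ethan-1-one F1. Its lithium enolate (LiN(iPr)2, THF, −78 °C) would be alkylated with 18 to the alkynyl ketone F2. KN(SiMe3)2 (THF/toluene, −78 °C to rt) would then add the enolate carbon (future C2) to the methyl-bearing alkyne carbon (future C3) in a 6-endo-dig closure and give, after tautomerisation, the 1-naphthol F3. Fremy's salt, (KO3S)2NO, in buffered CH2Cl2/water with methyltrioctylammonium chloride would oxidise F3 at its free para position C4 to 29.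

Step 5. The sulfonyl carbanion may take the acetyl group of 6 (acyl transfer) instead of displacing bromide. The fallback sets out from 6 and returns at alkoxide 9, with no ester present during the coupling. iBu2AlH (CH2Cl2, −78 °C) would reduce the acetate of 6 to 12-bromofarnesol F4. F4 would be added at −78 °C to two equivalents of lithiated sulfone 7: the first equivalent deprotonates the hydroxyl to the lithium alkoxide F5 (returning recoverable 3), and the second is alkylated by the allylic bromide. This gives 9 directly, which is desulfonylated with PdCl2(dppp) and LiBHEt3 as in step 6.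

Step 7. Facial selectivity may be incomplete, the hydrogenation may stall on the poorly soluble C35 alcohol, or remote olefins may be partly reduced at high pressure; the stereocentre set here cannot be corrected later. The fallback sets out from 10 and returns at 11 by an organocatalytic route. MnO2 (CH2Cl2, rt) would oxidise 10 to all-E-heptaprenal F6. Iminium-mediated transfer hydrogenation with a Hantzsch ester and the morpholinium salt of (S)-TRIP (the antipode of the salt that turns citral into (R)-citronellal; dioxane, 50 °C) would give (S)-2,3-dihydroheptaprenal F7. NaBH4 (MeOH/THF, 0 °C) would reduce F7 to 11.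

Further compounds

F1 | step 16 | 1-[2-(prop-1-yn-1-yl)phenyl]ethan-1-one | CC#Cc1ccccc1C(C)=O
F2 | step 16 | (4E,9R,12E,16E,20E,24E,28E)-5,9,13,17,21,25,29,33-octamethyl-1-[2-(prop-1-yn-1-yl)phenyl]tetratriaconta-4,12,16,20,24,28,32-heptaen-1-one | CC(C)=CCC/C(C)=C/CC/C(C)=C/CC/C(C)=C/CC/C(C)=C/CC/C(C)=C/CC[C@H](C)CCC/C(C)=C/CCC(=O)c1ccccc1C#CC
F3 | step 16 | 3-methyl-2-[(2E,7R,10E,14E,18E,22E,26E)-3,7,11,15,19,23,27,31-octamethyldotriaconta-2,10,14,18,22,26,30-heptaen-1-yl]naphthalen-1-ol | CC(C)=CCC/C(C)=C/CC/C(C)=C/CC/C(C)=C/CC/C(C)=C/CC/C(C)=C/CC[C@H](C)CCC/C(C)=C/Cc1c(C)cc2ccccc2c1O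
F4 | step 5 | (2E,6E,10E)-12-bromo-3,7,11-trimethyldodeca-2,6,10-trien-1-ol | BrC/C(C)=C/CC/C(C)=C/CC/C(C)=C/CO
F5 | step 5 | lithium alkoxide of F4 | BrC/C(C)=C/CC/C(C)=C/CC/C(C)=C/CO[Li]
F6 | step 7 | (2E,6E,10E,14E,18E,22E)-3,7,11,15,19,23,27-heptamethyloctacosa-2,6,10,14,18,22,26-heptaenal | CC(C)=CCC/C(C)=C/CC/C(C)=C/CC/C(C)=C/CC/C(C)=C/CC/C(C)=C/CC/C(C)=C/C=O
F7 | step 7 | (3S,6E,10E,14E,18E,22E)-3,7,11,15,19,23,27-heptamethyloctacosa-6,10,14,18,22,26-hexaenal | CC(C)=CCC/C(C)=C/CC/C(C)=C/CC/C(C)=C/CC/C(C)=C/CC/C(C)=C/CC[C@H](C)CC=O
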